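Ring A (C1–C5, C10), a cyclohexane fused to the cyclopentane ring B at C5–C10, is opened by a retro-Diels–Alder cut of C1–C10 and C4–C5. In the forward sense, step 2 adds methyl (2Z)-2-methylpenta-2,4-dienoate, which already carries C18 and C19 on C4, across the C5=C10 bond of (R)-4-silyloxycyclopentenone, the future ring B. One operation closes ring A, fixes the quaternary C4 against the ring-B face and leaves the C2=C3 alkene for the late cis-diol. The C6 ketone then drives the second Diels–Alder that builds ring C, delivers the C10 oxygen by conjugate lactonisation, and becomes the C7 carboxyl by carbonylation. Ring D is closed last.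

Key step: step 2

Remark: gibberellin numbering is used (C7 = carboxyl carbon on C6, C17 = exocyclic CH2, C18 = methyl on C4, C19 = lactone carbonyl); α is the face of the lactone bridge, β the opposite face.
Assumption: compounds 1, 2, 4, 6 and 9 are taken as commercially available.

Step 1
Reactants: 1 acrolein; 2 methyl 2-[bis(2,2,2-trifluoroethoxy)phosphoryl]propanoate
Product: 3 methyl (2Z)-2-methylpenta-2,4-dienoate
Conditions: KHMDS, 18-crown-6, THF, −78 °C; then 1
Reagents that add atoms: none
Why: Still–Gennari olefination, in which the electron-poor bis(trifluoroethyl) phosphonate eliminates fast from the kinetically formed adduct, so the ester should end cis to the vinyl group (Z); no stereocentre is formed.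

Step 2
Reactants: 3 methyl (2Z)-2-methylpenta-2,4-dienoate; 4 (R)-4-(tert-butyldimethylsilyloxy)cyclopent-2-en-1-one
Product: 5 cis-fused AB Diels–Alder adduct
Conditions: 3 (3 equiv), BHT (cat.), CH2Cl2, 13 kbar, 35 °C
Reagents that add atoms: none
Why: Concerted, asynchronous [4+2] cycloaddition in which the unsubstituted diene terminus C1 bonds to the enone β-carbon C10 and the fully substituted terminus C4 to the α-carbon C5 (ortho orientation, reinforced by the methyl donor on C4 and the larger LUMO coefficient at C10). The closest known reaction type is the pressure- or Lewis-acid-promoted Diels–Alder reaction of cyclopent-2-enones, including 4-silyloxy derivatives, with 1-substituted butadienes. Ring A is closed by suprafacial addition of both diene termini to one face of the C5=C10 bond, so it is cis-fused to ring B. C10 and C5 are controlled by the C9 silyloxy group, which sends the diene to the opposite (β) face, and C4 by the endo transition state, in which the inside (Z) ester points away from ring B and ends cis to H5, on the later α face, while the outside methyl ends β. The step needs regio-, face- and endo-selectivity: the first comes from the polarisation of the enone, the second from the silyloxy group, and the third from secondary overlap with the C6 carbonyl and from the Z-ester itself, which would collide with ring B in the exo transition state. Only C4 is carried to the target, because C5 and C10 are re-set in steps 6 and 7 and C9 in steps 3 and 4, but the face on which C1 sits steers the second cycloaddition in step 4.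

Step 3
Reactants: 5 cis-fused AB Diels–Alder adduct; 6 3-bromo-1-(trimethylsilyl)prop-1-yne
Product: 8 AB propargyl enone, via alkylated silyloxy ketone 7 (not isolated)
Conditions: LDA, THF, −78 °C; 6, HMPA, −78 → −45 °C; then DBU, −45 → 23 °C
Reagents that add atoms: none
Why: Kinetic enolisation should occur at the unhindered C8 methylene (C5–H is tertiary and flanked by the quaternary C4), the β-silyloxy enolate is alkylated at low temperature by the reactive propargylic bromide as in α-alkylations of β-silyloxy carbonyl enolates, and E1cB loss of silanolate then gives the 2-substituted enone, so the C8 and C9 stereocentres disappear and their configuration is irrelevant.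

Step 4
Reactants: 8 AB propargyl enone; 9 2-(trimethylsilyloxy)buta-1,3-diene
Product: 11 ABC diketone, via silyl enol ether 10 (not isolated)
Conditions: 9 (5 equiv), CH2Cl2, 15 kbar, 40 °C; then 1 M HCl, THF, 0 °C
Reagents that add atoms: none
Why: Pressure-promoted Diels–Alder reaction of a 2-substituted cyclopentenone with a 2-silyloxydiene, in which the nucleophilic CH2 next to the silyloxy carbon bonds to the β-carbon C9 (para orientation, placing oxygen on C12) and the diene adds to the α face, anti to C1 on the neighbouring C10 and on the convex side of the cis-fused AB bicycle, which sets C8 (propargyl β) and C9 (H β) before acid hydrolyses the enol ether.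

Step 5
Reactants: 11 ABC diketone
Product: 12 ABC 12-ketal
Conditions: HOCH2CH2OH, PPTS, PhH, reflux (Dean–Stark)
Reagents that add atoms: ethylene glycol, OCCO
Why: Acid-catalysed ketalisation should be selective for the unhindered cyclohexanone carbonyl C12, because C6 is a cyclopentanone flanked by the quaternary C8 and the tertiary C5.

Step 6
Reactants: 12 ABC 12-ketal
Product: 13 dienone ester
Conditions: IBX, DMSO/PhF, 70 °C
Reagents that add atoms: none
Why: IBX dehydrogenation of a ketone to an enone, regiospecific because C5–H is the only α-hydrogen of the C6 ketone (C8 is quaternary); it gives the C5=C10 enone and erases the temporary C5 and C10 stereocentres.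

Step 7
Reactants: 13 dienone ester
Product: 15 keto lactone, via dienone acid 14 (not isolated)
Conditions: LiI, 2,6-lutidine, 120 °C; 1 M HCl work-up; then TsOH·H2O (cat.), PhMe, 60 °C
Reagents that add atoms: none
Why: Iodide cleaves the hindered methyl ester by SN2 attack at the methyl group, and acid then promotes intramolecular conjugate addition of the C19 acid to C10 of the protonated enone (a β,γ-unsaturated acid to γ-lactone closure); the carboxyl can reach C10 only from the α face on which it stands, so O10 is α, and ketonisation should place H5 β because the alternative is a trans-fused bicyclo[3.3.0]octane of lactone and ring B.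

Step 8
Reactants: 15 keto lactone
Product: 16 enol triflate
Conditions: KHMDS, THF, −78 °C; PhNTf2, −78 → 0 °C
Reagents that add atoms: N-phenyl-bis(trifluoromethanesulfonimide), O=S(=O)(N(c1ccccc1)S(=O)(=O)C(F)(F)F)C(F)(F)F
Why: Enol triflate formation from the potassium enolate, which can form only towards C5, while β-elimination of the lactone carboxylate is slowed because the C10–O bond lies close to the nodal plane of the enolate within the bridged lactone.

Step 9
Reactants: 16 enol triflate
Product: 17 unsaturated C7 ester
Conditions: Pd(OAc)2 (cat.), dppf (cat.), CO (1 atm), MeOH, Et3N, DMF, 55 °C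
Reagents that add atoms: carbon monoxide, [C-]#[O+]; methanol, CO
Why: Palladium-catalysed methoxycarbonylation of an enol triflate (oxidative addition, CO insertion, methanolysis) installs C7 on C6 without forming a stereocentre.

Step 10
Reactants: 17 unsaturated C7 ester
Product: 20 keto alkyne ester, via 6-epi ester 18 (not isolated), via ketal alkyne ester 19 (not isolated)
Conditions: SmI2, MeOH, THF, −78 → 0 °C; then NaOMe (cat.), MeOH, 23 °C; then 1 M HCl, THF, 23 °C
Reagents that add atoms: water, O
Why: Samarium diiodide conjugate reduction of the enoate should protonate C5 on the exposed β face (the only outcome that keeps lactone and ring B cis-fused), methoxide then equilibrates C6 to the more stable 6β-ester trans to C4 and removes the alkynyl silyl group, and aqueous acid unmasks the C12 ketone and re-closes any lactone opened by methoxide.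

Step 11
Reactants: 20 keto alkyne ester
Product: 21 2β,3β-diol
Conditions: OsO4 (cat.), NMO, acetone/H2O, 23 °C
Reagents that add atoms: N-methylmorpholine N-oxide, C[N+]1([O-])CCOCC1; water, O
Why: Catalytic osmium tetroxide cis-dihydroxylation should attack C2=C3 from the β face, anti to the lactone bridge of the 6-oxabicyclo[3.2.1]octane, giving the 2β,3β-diol, while the terminal alkyne is inert and no other alkene is present at this stage.

Step 12
Reactants: 21 2β,3β-diol
Product: 23 target methyl ester, via tris(triethylsilyl) enol ether 22 (not isolated)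
Conditions: TESOTf, Et3N, CH2Cl2, 0 °C; then [(JohnPhos)Au(MeCN)]SbF6 (cat.), CH2Cl2/MeOH, 23 °C; then 1 M HCl, THF/MeOH, 0 °C
Reagents that add atoms: none
Why: Gold(I)-catalysed 5-exo-dig Conia-ene-type carbocyclisation of a silyl enol ether onto the terminal alkyne forms C13–C16 and the exocyclic methylene; only the Δ12(13) enol ether can reach the alkyne without creating a trans-fused bicyclo[3.3.0]octane, the bridge geometry fixes C13, and the unreactive Δ11 isomer is returned to 21 on work-up for recycling.

Step 13
Reactants: 23 target methyl ester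
Product: 24 target CNP0307952.1
Conditions: n-PrSLi, HMPA, 23 °C; then 1 M HCl
Reagents that add atoms: none
Why: Thiolate SN2 demethylation of the hindered C7 methyl ester, a standard release of gibberellin 7-acids, leaves the tertiary-alkyl lactone untouched and avoids hydroxide, which could epimerise C3 by retro-aldol cleavage.

Compound list
1 | acrolein | C=CC=O | starting material
2 | methyl 2-[bis(2,2,2-trifluoroethoxy)phosphoryl]propanoate | COC(=O)C(C)P(=O)(OCC(F)(F)F)OCC(F)(F)F | starting material
3 | methyl (2Z)-2-methylpenta-2,4-dienoate | C=C/C=C(C)\C(=O)OC | intermediate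
4 | (R)-4-(tert-butyldimethylsilyloxy)cyclopent-2-en-1-one | O=C1C=C[C@H](O[Si](C)(C)C(C)(C)C)C1 | starting material
5 | cis-fused AB Diels–Alder adduct: ring A with C2=C3 and C4 bearing β-CH3 and α-CO2Me; ring B with C6=O, C8H2 and 9α-OTBS; H5 and H10 both α | O=C1C[C@@H](O[Si](C)(C)C(C)(C)C)[C@@H]2CC=C[C@@](C)(C(=O)OC)[C@H]12 | intermediate
6 | 3-bromo-1-(trimethylsilyl)prop-1-yne | C[Si](C)(C)C#CCBr | starting material
7 | alkylated silyloxy ketone: 5 with 8β-CH2C≡CSiMe3, trans to the 9α-OTBS | O=C1[C@H](CC#C[Si](C)(C)C)[C@@H](O[Si](C)(C)C(C)(C)C)[C@@H]2CC=C[C@@](C)(C(=O)OC)[C@H]12 | intermediate (not isolated)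
8 | AB propargyl enone: C6=O conjugated with C8=C9, C8 bearing CH2C≡CSiMe3; ring A as in 5 | O=C1C(CC#C[Si](C)(C)C)=C[C@@H]2CC=C[C@@](C)(C(=O)OC)[C@H]12 | intermediate
9 | 2-(trimethylsilyloxy)buta-1,3-diene | C=CC(=C)O[Si](C)(C)C | starting material
10 | ABC silyl enol ether: ring C cis-fused on the α face of ring B, C12(OSiMe3)=C13, 8β-propargyl, 9β-H | O=C1[C@@]3(CC#C[Si](C)(C)C)CC=C(O[Si](C)(C)C)C[C@H]3[C@@H]2CC=C[C@@](C)(C(=O)OC)[C@H]12 | intermediate (not isolated)
11 | ABC diketone: C6=O and C12=O, otherwise as 10 | O=C1[C@@]3(CC#C[Si](C)(C)C)CCC(=O)C[C@H]3[C@@H]2CC=C[C@@](C)(C(=O)OC)[C@H]12 | intermediate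
12 | ABC 12-ketal: 1,3-dioxolane at C12 | O=C1[C@@]3(CC#C[Si](C)(C)C)CCC4(OCCO4)C[C@H]3[C@@H]2CC=C[C@@](C)(C(=O)OC)[C@H]12 | intermediate
13 | dienone ester: C6=O conjugated with C5=C10, C2=C3 retained, C4 with β-CH3 and α-CO2Me | O=C1C2=C(CC=C[C@@]2(C)C(=O)OC)[C@@H]3CC4(OCCO4)CC[C@]13CC#C[Si](C)(C)C | intermediate
14 | dienone acid: 13 with free C19 carboxylic acid | O=C1C2=C(CC=C[C@@]2(C)C(=O)O)[C@@H]3CC4(OCCO4)CC[C@]13CC#C[Si](C)(C)C | intermediate (not isolated)
15 | keto lactone: 19,10α-lactone, 5β-H, C6=O, C2=C3 | O=C1[C@@H]2[C@@]3(C)C=CC[C@@]2(OC3=O)[C@@H]4CC5(OCCO5)CC[C@]14CC#C[Si](C)(C)C | intermediate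
16 | enol triflate: C6(OTf)=C5 | O=S(=O)(OC1=C2[C@@]3(C)C=CC[C@@]2(OC3=O)[C@@H]4CC5(OCCO5)CC[C@]14CC#C[Si](C)(C)C)C(F)(F)F | intermediate
17 | unsaturated C7 ester: C5=C6–CO2Me | COC(=O)C1=C2[C@@]3(C)C=CC[C@@]2(OC3=O)[C@@H]4CC5(OCCO5)CC[C@]14CC#C[Si](C)(C)C | intermediate
18 | 6-epi ester: 5β-H, 6α-CO2Me (expected kinetic epimer), silylalkyne and ketal retained | COC(=O)[C@@H]1[C@@H]2[C@@]3(C)C=CC[C@@]2(OC3=O)[C@@H]4CC5(OCCO5)CC[C@]14CC#C[Si](C)(C)C | intermediate (not isolated)
19 | ketal alkyne ester: 6β-CO2Me, terminal alkyne, 12-ketal | COC(=O)[C@H]1[C@@H]2[C@@]3(C)C=CC[C@@]2(OC3=O)[C@@H]4CC5(OCCO5)CC[C@]14CC#C | intermediate (not isolated)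
20 | keto alkyne ester: 12-ketone, 8β-propargyl, 6β-CO2Me, 19,10-lactone, C2=C3 | COC(=O)[C@H]1[C@@H]2[C@@]3(C)C=CC[C@@]2(OC3=O)[C@@H]4CC(=O)CC[C@]14CC#C | intermediate
21 | 2β,3β-diol of 20 | COC(=O)[C@H]1[C@@H]2[C@@]3(C)[C@@H](O)[C@@H](O)C[C@@]2(OC3=O)[C@@H]4CC(=O)CC[C@]14CC#C | intermediate
22 | tris(triethylsilyl) enol ether: 2β,3β-bis(OSiEt3), C12(OSiEt3)=C13 | COC(=O)[C@H]1[C@@H]2[C@@]3(C)[C@@H](O[Si](CC)(CC)CC)[C@@H](O[Si](CC)(CC)CC)C[C@@]2(OC3=O)[C@@H]4CC(O[Si](CC)(CC)CC)=CC[C@]14CC#C | intermediate (not isolated)
23 | target methyl ester (7-methyl ester of 24) | C=C1C[C@]23C[C@H]1C(=O)C[C@H]2[C@@]12C[C@H](O)[C@H](O)[C@@](C)(C(=O)O1)[C@H]2[C@@H]3C(=O)OC | intermediate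
24 | CNP0307952.1 | C=C1C[C@]23C[C@H]1C(=O)C[C@H]2[C@@]12C[C@H](O)[C@H](O)[C@@](C)(C(=O)O1)[C@H]2[C@@H]3C(=O)O | target

Total step count: 13. Longest linear sequence: 13 steps (1 and 2 → 3 → 5 → … → 24); 12 steps from enone 4.

Steps most likely to fail

Step 2. The Z-diene may react too slowly, because the inside ester disfavours the s-cis conformation, and it may isomerise to the E-diene or lose endo selectivity. The fallback sets out from 4 and uses a diene that is locked s-cis with C19 inside, 3-methyl-2H-pyran-2-one (CC1=CC=COC1=O). Cycloaddition under pressure, endo and anti to the silyloxy group, should give the bridged lactone adduct F1. Pd(PPh3)4 with ammonium formate then cleaves the allylic C1–O bond reductively to the acid F2, and TMSCHN2 converts F2 into 5, where the route is rejoined.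

Step 12. Silylation may give mainly the unproductive Δ11 enol ether, or protodesilylation may outrun cyclisation. The fallback sets out from 21 and closes ring D by an anionic ketone–alkyne cyclisation under equilibrating enolate conditions, where only the C13 enolate can close. The diol is first protected with 2,2-dimethoxypropane/PPTS as the acetonide F3, so that base cannot trigger retro-aldol epimerisation at C3. KOt-Bu in t-BuOH/DMSO then gives the cyclised acetonide F4, and aqueous acetic acid releases 23.

Step 10. The enoate radical anion may expel the γ-acyloxy (lactone) group, or the tetrasubstituted alkene may be reduced incompletely. The fallback avoids the enoate and sets out from 15. Wittig reaction with Ph3P=CHOMe gives the enol ether F5, and aqueous acid hydrolyses it, with loss of the ketal and equilibration at C6, to the 6β-aldehyde F6. Pinnick oxidation gives the acid F7, TMSCHN2 gives the methyl ester F8, and K2CO3/MeOH removes the alkynyl silyl group to give 20.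

Further compounds
F1 | step 2 | bridged lactone adduct of 4 and 3-methyl-2H-pyran-2-one (19,1-lactone, C2=C3, 9α-OTBS, C6=O) | O=C1C[C@@H](O[Si](C)(C)C(C)(C)C)[C@@H]2[C@@H]3C=C[C@@](C)(C(=O)O3)[C@H]12
F2 | step 2 | carboxylic acid corresponding to 5 | O=C1C[C@@H](O[Si](C)(C)C(C)(C)C)[C@@H]2CC=C[C@@](C)(C(=O)O)[C@H]12
F3 | step 12 | 2β,3β-acetonide of 21 | COC(=O)[C@H]1[C@@H]2[C@@]3(C)[C@H]5OC(C)(C)O[C@H]5C[C@@]2(OC3=O)[C@@H]4CC(=O)CC[C@]14CC#C
F4 | step 12 | 2β,3β-acetonide of 23 | C=C1C[C@]23C[C@H]1C(=O)C[C@H]2[C@@]12C[C@@H]4OC(C)(C)O[C@@H]4[C@@](C)(C(=O)O1)[C@H]2[C@@H]3C(=O)OC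
F5 | step 10 | C6 methoxymethylene enol ether of 15 (E/Z mixture) | COC=C1[C@@H]2[C@@]3(C)C=CC[C@@]2(OC3=O)[C@@H]4CC5(OCCO5)CC[C@]14CC#C[Si](C)(C)C
F6 | step 10 | 6β-aldehyde with free 12-ketone and silylalkyne | O=C[C@H]1[C@@H]2[C@@]3(C)C=CC[C@@]2(OC3=O)[C@@H]4CC(=O)CC[C@]14CC#C[Si](C)(C)C
F7 | step 10 | 6β-carboxylic acid from F6 | OC(=O)[C@H]1[C@@H]2[C@@]3(C)C=CC[C@@]2(OC3=O)[C@@H]4CC(=O)CC[C@]14CC#C[Si](C)(C)C
F8 | step 10 | 6β-methyl ester with silylalkyne (C-silyl derivative of 20) | COC(=O)[C@H]1[C@@H]2[C@@]3(C)C=CC[C@@]2(OC3=O)[C@@H]4CC(=O)CC[C@]14CC#C[Si](C)(C)C
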